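Ring A carries oxygen on all four carbons C5–C8, with O5 and O8 para and OMe on C6 and C7. This is the carbon–oxygen pattern of a squaric ester, and the C4a–C8a edge is the free C5=C6 alkene of a 3-oxygenated 4-pyranone (ring C).
Cuts, in order: the O–CH3 bonds at O5 and O8 and the benzyl group on O3; C8–C8a (electrocyclic), with C5–C8 re-closed to a cyclobutenone; C4a–C5 (pyranonylmagnesium plus squarate C=O); the C–I bond; the C4–O bond and ring C back to a 2-furylcarbinol; C2–C1' (aryl Grignard addition).
Forward: ring B is bought. Ring C is grown from the furan by Achmatowicz rearrangement, epoxidation and acid isomerisation. Ring A is annulated last by a Moore rearrangement, followed by two O-methylations and debenzylation.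
Stereochemistry: the target is achiral. The sp3 centres of 4–7, 13 and 15 are assumed to be carried as racemates or mixtures, drawn without configuration, because each becomes sp2 later. Only the alkene geometry of ketene 14 matters.

Key step: step 9

Step 1
Reactants: 1 furfural; 2 4-bromoanisole
Product: 4 furan-2-yl(4-methoxyphenyl)methanol (racemic), via 4-methoxyphenylmagnesium bromide 3 (not isolated)
Conditions: Mg, THF, reflux; then 1, 0 °C to rt; aq NH4Cl
Reagents that add atoms: none
Why: Grignard addition to a non-enolisable heteroaryl aldehyde forms the future C2–C1' bond; the carbinol centre arises racemic, which is immaterial because it becomes sp2 in step 5, and the neutral quench spares the acid-labile, doubly activated alcohol.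

Step 2
Reactants: 4 furan-2-yl(4-methoxyphenyl)methanol
Product: 5 6-hydroxy-2-(4-methoxyphenyl)-2H-pyran-3(6H)-one (anomeric mixture)
Conditions: NBS, NaHCO3, THF–H2O 4:1, 0 °C
Reagents that add atoms: water, O
Why: Achmatowicz rearrangement: the furan, by far the most electron-rich π system present, is oxidised by NBS in water to the cis-enedione, whose aldehyde carbon is captured by the carbinol oxygen to give the pyranone hemiacetal, while the bicarbonate buffer prevents acid-induced ionisation of the substrate.

Step 3
Reactants: 5 6-hydroxy-2-(4-methoxyphenyl)-2H-pyran-3(6H)-one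
Product: 6 6-methoxy-2-(4-methoxyphenyl)-2H-pyran-3(6H)-one
Conditions: HC(OMe)3, BF3·OEt2 (cat.), CH2Cl2, 0 °C
Reagents that add atoms: trimethyl orthoformate, COC(OC)OC
Why: Acid-catalysed acetalisation through the allylic oxocarbenium ion at C6, the usual capping of Achmatowicz hemiacetals, locks the ring against opening under the basic conditions of step 4, and methoxide is too poor a leaving group to trigger oxidopyrylium formation.

Step 4
Reactants: 6 6-methoxy-2-(4-methoxyphenyl)-2H-pyran-3(6H)-one
Product: 7 2-methoxy-4-(4-methoxyphenyl)-3,7-dioxabicyclo[4.1.0]heptan-5-one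
Conditions: 30% aq H2O2, NaOH (cat.), MeOH, 0 °C
Reagents that add atoms: hydrogen peroxide, OO
Why: Weitz–Scheffer nucleophilic epoxidation of the enone, established for 6-alkoxy-2H-pyran-3(6H)-ones in the maltol series, places the missing oxygen on pyranone C4; the relative configuration is irrelevant because all four sp3 centres are lost in step 5.

Step 5
Reactants: 7 2-methoxy-4-(4-methoxyphenyl)-3,7-dioxabicyclo[4.1.0]heptan-5-one
Product: 8 3-hydroxy-2-(4-methoxyphenyl)-4H-pyran-4-one
Conditions: 2 M aq H2SO4, 1,4-dioxane, reflux
Reagents that add atoms: none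
Why: Acid-induced isomerisation of the α,β-epoxy ketone to the C4-oxygenated diosphenol, β-elimination of methanol from the C6 acetal and enolisation at C2 give the γ-pyrone, the sequence by which maltol-type 3-hydroxy-4-pyranones are made from furfuryl alcohols, with the weakly aromatic product as thermodynamic sink.

Step 6
Reactants: 8 3-hydroxy-2-(4-methoxyphenyl)-4H-pyran-4-one
Product: 9 3-(benzyloxy)-2-(4-methoxyphenyl)-4H-pyran-4-one
Conditions: BnBr, K2CO3, DMF, 60 °C
Reagents that add atoms: benzyl bromide, BrCc1ccccc1
Why: Williamson etherification of the acidic enolic hydroxyl, routine for maltol and kojic acid; benzyl is chosen because it tolerates the iodination, the Grignard reagent, the thermolysis and the basic methylation and can be removed at the end without touching a methyl ether.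

Step 7
Reactants: 9 3-(benzyloxy)-2-(4-methoxyphenyl)-4H-pyran-4-one
Product: 10 3-(benzyloxy)-5-iodo-2-(4-methoxyphenyl)-4H-pyran-4-one
Conditions: I2 (0.6 equiv), (NH4)2Ce(NO3)6 (1.1 equiv), MeCN, 65 °C
Reagents that add atoms: iodine, II
Why: Oxidative electrophilic α-iodination of a γ-pyrone with I2 and (NH4)2Ce(NO3)6, known for chromones and flavones including 4'-methoxy-substituted ones: C5 is the nucleophilic β-carbon of the O1–C6=C5 enol ether, C2 and C3 are fully substituted, and the anisyl ring is para-blocked and deactivated by conjugation with the pyranone.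

Step 8
Reactants: 10 3-(benzyloxy)-5-iodo-2-(4-methoxyphenyl)-4H-pyran-4-one; 11 dimethyl squarate
Product: 13 4-[5-(benzyloxy)-6-(4-methoxyphenyl)-4-oxo-4H-pyran-3-yl]-4-hydroxy-2,3-dimethoxycyclobut-2-en-1-one (racemic), via pyranonylmagnesium chloride 12 (not isolated)
Conditions: iPrMgCl·LiCl, THF, −40 °C; then cannulated into 11 (1.5 equiv), THF, −78 °C; aq NH4Cl
Reagents that add atoms: none
Why: Iodine–magnesium exchange with the turbo-Grignard reagent, precedented for cyclic α-iodo-β-alkoxy enones such as 5-iodo-1,3-dioxin-4-ones and 5-iodouracils, should outrun addition to the pyranone at −40 °C and give a carbonyl-chelated alkenylmagnesium species that does not β-eliminate at this temperature, and 1,2-addition of sp2 organometallics to one carbonyl of dimethyl squarate is the standard entry to 4-hydroxycyclobutenones; the new carbinol centre is racemic and vanishes in step 9.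

Step 9
Reactants: 13 4-[5-(benzyloxy)-6-(4-methoxyphenyl)-4-oxo-4H-pyran-3-yl]-4-hydroxy-2,3-dimethoxycyclobut-2-en-1-one
Product: 16 3-(benzyloxy)-5,8-dihydroxy-6,7-dimethoxy-2-(4-methoxyphenyl)-4H-chromen-4-one, via dienylketene 14 (not isolated), via cyclohexadienone 15 (not isolated)
Conditions: PhMe (degassed), reflux (110 °C), Ar
Reagents that add atoms: none
Why: Heating cleaves the C1–C4 σ bond of the cyclobutenone in a conrotatory 4π opening and gives dienylketene 14, whose ketene is conjugated through the two methoxy-bearing carbons with the C5=C6 bond of the pyranone (numbering of 9). The ketene carbon then bonds to pyranone C6 (target C8–C8a) in a thermally allowed disrotatory 6π electrocyclisation, which is the mode by which the six-membered ring A closes, and dienone 15 tautomerises to the aromatic hydroquinone 16 with the squarate carbons ending as C5, C6, C7 and C8. This is the Moore rearrangement of 4-alkenyl- and 4-(hetero)aryl-4-hydroxycyclobutenones, and the weakly aromatic pyranone should behave like an alkenyl rather than an aryl substituent, so that toluene reflux should suffice. Two selectivities are needed: the pyranonyl group must turn inward on opening, which the strong outward preference of the donor hydroxyl enforces (torquoselectivity), and closure must occur at C6, the only sp2 CH next to the attachment point, since the other neighbour is the C4 carbonyl carbon. No stereocentre survives, because the carbinol carbon of 13 becomes sp2 in 14 and the C8a–H centre of 15 is lost on enolisation. Aromatisation and the hydrogen bond from the new 5-OH to C4=O supply the driving force, and degassed solvent under argon keeps the electron-rich hydroquinone from oxidising.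

Step 10
Reactants: 16 3-(benzyloxy)-5,8-dihydroxy-6,7-dimethoxy-2-(4-methoxyphenyl)-4H-chromen-4-one
Product: 17 3-(benzyloxy)-5,6,7,8-tetramethoxy-2-(4-methoxyphenyl)-4H-chromen-4-one
Conditions: Me2SO4 (excess), K2CO3, acetone, reflux, Ar
Reagents that add atoms: dimethyl sulfate, COS(=O)(=O)OC
Why: Williamson-type O-methylation of both phenols, the classical permethylation of polyhydroxyflavones; the 8-OH should react fast, the hydrogen-bonded 5-OH needs excess reagent and prolonged reflux, and exclusion of air keeps the hydroquinone anion from being oxidised before it is capped.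

Step 11
Reactants: 17 3-(benzyloxy)-5,6,7,8-tetramethoxy-2-(4-methoxyphenyl)-4H-chromen-4-one
Product: 18 3-hydroxy-5,6,7,8-tetramethoxy-2-(4-methoxyphenyl)-4H-chromen-4-one (target)
Conditions: H2 (1 atm), 10% Pd/C, EtOAc–MeOH, rt
Reagents that add atoms: none
Why: Catalytic hydrogenolysis of the benzylic C–O bond, the customary last step of flavonol syntheses, frees the 3-OH while the tetrasubstituted C2=C3 bond, the carbonyl group and the five methyl ethers are inert at one atmosphere and room temperature.

Compound list
1 | furfural | O=Cc1ccco1 | starting material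
2 | 4-bromoanisole | COc1ccc(Br)cc1 | starting material
3 | 4-methoxyphenylmagnesium bromide (not isolated) | COc1ccc([Mg]Br)cc1 | intermediate
4 | furan-2-yl(4-methoxyphenyl)methanol (racemic) | COc1ccc(C(O)c2ccco2)cc1 | intermediate
5 | 6-hydroxy-2-(4-methoxyphenyl)-2H-pyran-3(6H)-one (racemic, anomeric mixture) | COc1ccc(C2OC(O)C=CC2=O)cc1 | intermediate
6 | 6-methoxy-2-(4-methoxyphenyl)-2H-pyran-3(6H)-one (racemic, diastereomer mixture) | COc1ccc(C2OC(OC)C=CC2=O)cc1 | intermediate
7 | 2-methoxy-4-(4-methoxyphenyl)-3,7-dioxabicyclo[4.1.0]heptan-5-one (racemic, diastereomer mixture) | COc1ccc(C2OC(OC)C3OC3C2=O)cc1 | intermediate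
8 | 3-hydroxy-2-(4-methoxyphenyl)-4H-pyran-4-one | COc1ccc(-c2occc(=O)c2O)cc1 | intermediate
9 | 3-(benzyloxy)-2-(4-methoxyphenyl)-4H-pyran-4-one | COc1ccc(-c2occc(=O)c2OCc2ccccc2)cc1 | intermediate
10 | 3-(benzyloxy)-5-iodo-2-(4-methoxyphenyl)-4H-pyran-4-one | COc1ccc(-c2occ(I)c(=O)c2OCc2ccccc2)cc1 | intermediate
11 | dimethyl squarate (3,4-dimethoxycyclobut-3-ene-1,2-dione) | COC1=C(OC)C(=O)C1=O | starting material
12 | [5-(benzyloxy)-6-(4-methoxyphenyl)-4-oxo-4H-pyran-3-yl]magnesium chloride (not isolated) | COc1ccc(-c2occ([Mg]Cl)c(=O)c2OCc2ccccc2)cc1 | intermediate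
13 | 4-[5-(benzyloxy)-6-(4-methoxyphenyl)-4-oxo-4H-pyran-3-yl]-4-hydroxy-2,3-dimethoxycyclobut-2-en-1-one (racemic) | COC1=C(OC)C(O)(c2coc(-c3ccc(OC)cc3)c(OCc3ccccc3)c2=O)C1=O | intermediate
14 | (3Z)-4-[5-(benzyloxy)-6-(4-methoxyphenyl)-4-oxo-4H-pyran-3-yl]-4-hydroxy-2,3-dimethoxybuta-1,3-dien-1-one (dienylketene, not isolated) | O=C=C(OC)/C(OC)=C(/O)c1coc(-c2ccc(OC)cc2)c(OCc2ccccc2)c1=O | intermediate
15 | 3-(benzyloxy)-5-hydroxy-6,7-dimethoxy-2-(4-methoxyphenyl)-4H-chromene-4,8(8aH)-dione (racemic, not isolated) | COC1=C(OC)C(=O)C2OC(-c3ccc(OC)cc3)=C(OCc3ccccc3)C(=O)C2=C1O | intermediate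
16 | 3-(benzyloxy)-5,8-dihydroxy-6,7-dimethoxy-2-(4-methoxyphenyl)-4H-chromen-4-one | COc1ccc(-c2oc3c(O)c(OC)c(OC)c(O)c3c(=O)c2OCc2ccccc2)cc1 | intermediate
17 | 3-(benzyloxy)-5,6,7,8-tetramethoxy-2-(4-methoxyphenyl)-4H-chromen-4-one | COc1ccc(-c2oc3c(OC)c(OC)c(OC)c(OC)c3c(=O)c2OCc2ccccc2)cc1 | intermediate
18 | 3-hydroxy-5,6,7,8-tetramethoxy-2-(4-methoxyphenyl)-4H-chromen-4-one | COc1ccc(-c2oc3c(OC)c(OC)c(OC)c(OC)c3c(=O)c2O)cc1 | target

Total step count: 11. Longest linear sequence: 11 steps, from 1 or 2 to 18. Compound 11 enters as bought material in step 8.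

Steps most likely to fail

Step 8.
- Risk: the isopropyl Grignard reagent may attack the electrophilic pyranone in competition with the exchange. The C5-metalated pyranone may open by β-elimination of the O1 enolate on warming. The addition to the squarate carbonyl may be sluggish or go twice.
- Fallback: this sets out from 9 and needs no halide. Carbonyl-directed C–H zincation with TMP2Zn·2MgCl2·2LiCl in THF at −30 °C is the behaviour known for position 3 of chromones, where MgCl2 bound to the carbonyl oxygen steers the amide base to the adjacent C–H. It should give bis[5-(benzyloxy)-6-(4-methoxyphenyl)-4-oxo-4H-pyran-3-yl]zinc F1. Its covalent C–Zn bonds do not β-eliminate, and no alkyl nucleophile is present in the flask.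
- Return: the MgCl2 in the mixture should promote addition of F1 to the strained carbonyl of 11 (MgCl2-accelerated carbonyl addition of organozinc reagents). An NH4Cl quench brings the route back at 13.

Step 9.
- Risk: the hydroxyl may partly rotate inward, so that the ketene is trapped by that OH (lactonisation). Closure onto the electron-poor pyranone alkene may be slow, with loss of the ketene to oligomerisation. The hydroquinone may oxidise in air during isolation.
- Fallback: this sets out from 13. The tertiary alcohol is methylated with MeI and Ag2O in MeCN at rt, a known capping of 4-hydroxycyclobutenones, to give 4-[5-(benzyloxy)-6-(4-methoxyphenyl)-4-oxo-4H-pyran-3-yl]-2,3,4-trimethoxycyclobut-2-en-1-one F2.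
- Same bonds, different substrate: the methoxy group also rotates outward and cannot intercept the ketene. Thermolysis in degassed toluene or p-xylene should therefore form the same bonds and give 3-(benzyloxy)-8-hydroxy-5,6,7-trimethoxy-2-(4-methoxyphenyl)-4H-chromen-4-one F3, a much less oxidisable monophenol in which the awkward 5-oxygen is already methylated.
- Return: one methylation with Me2SO4 and K2CO3 in acetone brings the route back at 17.

Step 7.
- Risk: the anisyl ring may be iodinated ortho to its methoxy group. The cerium salt may oxidatively remove the benzyl group. Conversion may be incomplete because a monocyclic pyranone is only a weak nucleophile.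
- Fallback: this sets out from 9 and uses ionic addition–elimination in place of oxidative substitution. Br2 in CH2Cl2 at 0 °C should add across the C5=C6 enol ether bond to give 5-(benzyloxy)-2,3-dibromo-6-(4-methoxyphenyl)-2,3-dihydro-4H-pyran-4-one F4. Et3N then removes the acidic α-proton together with the bromide next to the ring oxygen, giving 3-(benzyloxy)-5-bromo-2-(4-methoxyphenyl)-4H-pyran-4-one F5.
- Return: copper-catalysed halogen exchange (aromatic Finkelstein reaction: NaI, CuI cat., trans-N,N'-dimethylcyclohexane-1,2-diamine, 1,4-dioxane, 110 °C) brings the route back at 10.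

Further compounds
F1 | step 8 | bis[5-(benzyloxy)-6-(4-methoxyphenyl)-4-oxo-4H-pyran-3-yl]zinc | COc1ccc(-c2occ([Zn]c3coc(-c4ccc(OC)cc4)c(OCc4ccccc4)c3=O)c(=O)c2OCc2ccccc2)cc1
F2 | step 9 | 4-[5-(benzyloxy)-6-(4-methoxyphenyl)-4-oxo-4H-pyran-3-yl]-2,3,4-trimethoxycyclobut-2-en-1-one (racemic) | COC1=C(OC)C(OC)(c2coc(-c3ccc(OC)cc3)c(OCc3ccccc3)c2=O)C1=O
F3 | step 9 | 3-(benzyloxy)-8-hydroxy-5,6,7-trimethoxy-2-(4-methoxyphenyl)-4H-chromen-4-one | COc1ccc(-c2oc3c(O)c(OC)c(OC)c(OC)c3c(=O)c2OCc2ccccc2)cc1
F4 | step 7 | 5-(benzyloxy)-2,3-dibromo-6-(4-methoxyphenyl)-2,3-dihydro-4H-pyran-4-one (racemic, configuration not relevant) | COc1ccc(C2=C(OCc3ccccc3)C(=O)C(Br)C(Br)O2)cc1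
F5 | step 7 | 3-(benzyloxy)-5-bromo-2-(4-methoxyphenyl)-4H-pyran-4-one | COc1ccc(-c2occ(Br)c(=O)c2OCc2ccccc2)cc1
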